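The route takes the benzene ring apart into three alkynes. Its atoms C4a, C5 (CH3), C6 (H), C7 (OH), C8 (H) and C8a (O1) form a 1,2,3,5-substituted arene. The methyl and hydroxyl positions are the reverse of what orcinol condensations give. The pairs C8a/C8 and C4a/C5 are already linked through O1–C2–C3–C4 of the pyran ring. One [2+2+2] cycloaddition of a tethered diyne with an ethynylboronate forms C4a–C8a, C5–C6 and C7–C8, closes both rings, and leaves boron at C7 as the phenol placeholder. The diyne is a tert-alkyl ethynyl ether with a pent-3-ynyl arm. It is made from (R)-linalool, whose carbinol carbon becomes C2 with no bond to it broken.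

Key step: step 6

Assumption: commercial (R)-(−)-linalool is taken as enantiopure, since it is the only source of the C2 (R) configuration; chroman numbering is used for the bicycle, and the side chain is numbered C1' (on C2) to C8' (bearing CO2H).

Step 1
Reactants: 1 (R)-linalool; 2 trichloroethylene
Product: 5 (R)-3-[(E)-1,2-dichloroethenyloxy]-3,7-dimethylocta-1,6-diene, via potassium linaloolate 3 (not isolated), via dichloroacetylene 4 (not isolated)
Conditions: KH, THF, 0 °C to rt; then 2, −50 °C to rt
Reagents that add atoms: potassium hydride, [K+].[H-] (potassium of 3 only)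
Why: O-Dichlorovinylation by the trichloroethylene method: base turns 2 into dichloroacetylene, the tertiary alkoxide adds to it in anti fashion to give the E ether without touching any bond of the stereocentre, and the group also masks the hydroxyl so that no alkoxide can later close an oxetane onto the activated primary carbon.

Step 2
Reactants: 5 dichlorovinyl ether of linalool
Product: 7 (R)-3-[(E)-1,2-dichloroethenyloxy]-3,7-dimethyloct-6-en-1-ol, via B-alkyl-9-BBN adduct 6 (not isolated)
Conditions: 9-BBN (1.1 equiv), THF, 0 °C to rt; then 3 M NaOH, 30% H2O2, 0 °C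
Reagents that add atoms: 9-borabicyclo[3.3.1]nonane, B1C2CCCC1CCC2 (stays in 6 only); hydrogen peroxide, OO (hydroxyl oxygen of 7)
Why: Hydroboration–oxidation: 9-BBN adds in anti-Markovnikov sense to the monosubstituted vinyl group much faster than to the trisubstituted alkene or the chlorine-deactivated enol ether, and alkaline peroxide then replaces boron by hydroxyl.

Step 3
Reactants: 7 primary alcohol
Product: 8 (R)-6-[(E)-1,2-dichloroethenyloxy]-8-iodo-2,6-dimethyloct-2-ene
Conditions: I2, PPh3, imidazole, CH2Cl2, 0 °C to rt
Reagents that add atoms: iodine, [I][I]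
Why: Appel-type iodination (Garegg–Samuelsson conditions): the unhindered primary alcohol is displaced by iodide through its oxyphosphonium salt under near-neutral conditions that spare both alkenes.

Step 4
Reactants: 8 primary iodide; 9 propyne
Product: 11 (R)-6-[(E)-1,2-dichloroethenyloxy]-2,6-dimethylundec-2-en-9-yne, via 1-propynyllithium 10 (not isolated)
Conditions: 9, n-BuLi, THF, −78 °C to 0 °C; then 8, DMPU, 0 °C to rt
Reagents that add atoms: n-butyllithium, [Li]CCCC (lithium of 10 only)
Why: SN2 alkylation of a lithium acetylide by a primary iodide in a dipolar aprotic cosolvent; the E-dichlorovinyl ether should survive because its vinylic hydrogen lies cis to the chlorine on the oxygen-bearing carbon, so no anti-periplanar loss of HCl is open to a base as weak as an acetylide.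

Step 5
Reactants: 11 dichlorovinyl ether enyne
Product: 14 (R)-6-(ethynyloxy)-2,6-dimethylundec-2-en-9-yne, via chloroethynyl ether 12 (not isolated), via lithium alkoxyacetylide 13 (not isolated)
Conditions: n-BuLi (2.2 equiv), THF, −78 °C to −40 °C; MeOH, −78 °C; cold work-up, filtration through Et3N-deactivated silica at 0 °C, used at once
Reagents that add atoms: n-butyllithium, [Li]CCCC (lithium of 13 only)
Why: Second half of the trichloroethylene ynol ether synthesis: n-BuLi removes HCl, a second equivalent exchanges the alkynyl chlorine for lithium, and cold protonation gives the terminal ethynyl ether, which is released only now and kept cold because tert-alkyl ynol ethers fragment by a retro-ene path on warming.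

Step 6
Reactants: 14 ethynyl ether diyne; 15 2-ethynyl-4,4,5,5-tetramethyl-1,3,2-dioxaborolane (ethynylboronic acid pinacol ester)
Product: 16 2-[(2R)-2,5-dimethyl-2-(4-methylpent-3-en-1-yl)chroman-7-yl]-4,4,5,5-tetramethyl-1,3,2-dioxaborolane
Conditions: Cp*RuCl(cod) (5–10 mol %), 15 (3 equiv), ClCH2CH2Cl, 0 °C to 20 °C, 14 added slowly by syringe pump, argon
Reagents that add atoms: none
Why: Proposed new method: loss of cod from Cp*RuCl(cod) gives a divalent ruthenium fragment that binds both alkynes of 14 and couples them oxidatively to a ruthenacyclopentadiene (new bond C4a–C8a), after which 15 coordinates, inserts and is released by reductive elimination (new bonds C5–C6 and C7–C8). The closest known reaction type is the room-temperature Cp*RuCl(cod)-catalysed [2+2+2] cycloaddition of 1,6- and 1,7-diynes with ethynylboronates, together with the closure of ynamide-tethered diynes to indolines; new here are the alkoxyalkyne oxygen inside the tether and the tert-alkyl ethynyl ether. The dihydropyran ring (O1, C2, C3, C4, C4a, C8a) closes in the intramolecular oxidative coupling, favoured by the fully substituted C2 (Thorpe–Ingold effect) and the short C–O bonds, and the benzene ring closes by the intermolecular insertion and reductive elimination. No stereocentre is created, and C2 stays R because none of its four bonds takes part. The step needs regioselectivity, which sterics should secure: the bulky boryl carbon of 15 bonds to the unsubstituted terminus C8 and its CH end to the methyl-bearing C5, which puts boron at C7, meta to the methyl group. It also needs chemoselectivity and mildness: slow addition of 14 to excess 15 curbs self-coupling, the trisubstituted alkene binds too weakly to compete, and 20 °C or below keeps the ynol ether clear of retro-ene fragmentation.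

Step 7
Reactants: 16 chroman boronate
Product: 17 (2R)-2,5-dimethyl-2-(4-methylpent-3-en-1-yl)chroman-7-ol
Conditions: 30% H2O2, 1 M NaOH, THF, 0 °C
Reagents that add atoms: hydrogen peroxide, OO
Why: Oxidative deborylation: hydroperoxide adds to boron and the aryl group shifts from boron to oxygen at the same ring carbon, so the hydroxyl lands on C7, while the unactivated alkene is inert to alkaline peroxide.

Step 8
Reactants: 17 chromanol
Product: 18 tert-butyl{[(2R)-2,5-dimethyl-2-(4-methylpent-3-en-1-yl)chroman-7-yl]oxy}dimethylsilane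
Conditions: TBSCl, imidazole, DMF, rt
Reagents that add atoms: tert-butyldimethylsilyl chloride, CC(C)(C)[Si](C)(C)Cl
Why: Routine imidazole-promoted O-silylation shields the electron-rich phenol from the oxidant of step 9 and from the bases of steps 12 and 13, and an aryl silyl ether is chosen because hydroxide removes it in step 14.

Step 9
Reactants: 18 silyl ether
Product: 20 (E)-5-[(2R)-7-(tert-butyldimethylsilyloxy)-2,5-dimethylchroman-2-yl]-2-methylpent-2-en-1-ol, via E-enal 19 (not isolated)
Conditions: SeO2 (0.1 equiv), salicylic acid (0.1 equiv), t-BuOOH, CH2Cl2, 0 °C to rt; then NaBH4, MeOH, 0 °C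
Reagents that add atoms: tert-butyl hydroperoxide, CC(C)(C)OO (terminal oxidant); selenium dioxide, O=[Se]=O (oxygen carrier)
Why: Riley-type allylic oxidation with catalytic SeO2: ene reaction and [2,3]-sigmatropic shift of the allylseleninic acid functionalise only the methyl group trans to the chain, which fixes the E geometry of C3'=C4', and NaBH4 returns the over-oxidised portion 19 to 20.

Step 10
Reactants: 20 allylic alcohol
Product: 21 (2R)-2-[(E)-5-bromo-4-methylpent-3-en-1-yl]-7-(tert-butyldimethylsilyloxy)-2,5-dimethylchroman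
Conditions: CBr4, PPh3, CH2Cl2, −20 °C to 0 °C
Reagents that add atoms: carbon tetrabromide, BrC(Br)(Br)Br
Why: Appel bromination: SN2 displacement at the primary allylic carbon proceeds without allylic transposition or loss of the E geometry and leaves the aryl silyl ether intact.

Step 11
Reactants: 22 acetaldehyde; 23 tert-butylamine
Product: 24 (E)-N-tert-butylethanimine
Conditions: neat, 0 °C; K2CO3 (drying); distillation
Reagents that add atoms: none
Why: Simple imine condensation, in which the bulky tert-butyl group holds back self-aldol chemistry of the aldimine.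

Step 12
Reactants: 21 allylic bromide; 24 aldimine
Product: 27 (E)-7-[(2R)-7-(tert-butyldimethylsilyloxy)-2,5-dimethylchroman-2-yl]-4-methylhept-4-enal, via lithiated aldimine 25 (not isolated), via alkylated aldimine 26 (not isolated)
Conditions: 24, LiN(i-Pr)2, THF, 0 °C; 21, −78 °C to 0 °C; then aq. oxalic acid, Et2O, rt
Reagents that add atoms: lithium diisopropylamide, [Li]N(C(C)C)C(C)C (lithium of 25 only); water, O (carbonyl oxygen of 27)
Why: Stork-type metalloenamine alkylation: the lithiated aldimine serves as an acetaldehyde enolate equivalent that attacks the primary allylic bromide in SN2 fashion and adds C6' and C7', and mild aqueous acid frees the aldehyde without harming the silyl ether.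

Step 13
Reactants: 27 aldehyde; 28 ethyl 2-[bis(2,2,2-trifluoroethoxy)phosphoryl]propanoate (racemic)
Product: 30 ethyl (2Z,6E)-9-[(2R)-7-(tert-butyldimethylsilyloxy)-2,5-dimethylchroman-2-yl]-2,6-dimethylnona-2,6-dienoate, via potassium phosphonate carbanion 29 (not isolated)
Conditions: 28, KN(SiMe3)2, 18-crown-6, THF, −78 °C; then 27, −78 °C
Reagents that add atoms: potassium bis(trimethylsilyl)amide, C[Si](C)(C)[N-][Si](C)(C)C.[K+] (potassium of 29 only)
Why: Still–Gennari olefination: with the electron-poor trifluoroethyl phosphonate and a crown-ether-separated potassium ion the kinetic adduct collapses faster than it reverts, which places ester and chain cis and sets the 2Z geometry of C7'=C8'.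

Step 14
Reactants: 30 silylated Z-ester
Product: 31 (2Z,6E)-9-[(2R)-7-hydroxy-2,5-dimethylchroman-2-yl]-2,6-dimethylnona-2,6-dienoic acid (target)
Conditions: LiOH·H2O (excess), THF/MeOH/H2O, 45 °C; then 1 M HCl to pH 3
Reagents that add atoms: lithium hydroxide, [Li+].[OH-]
Why: Saponification of the ester, in which hydroxide also cleaves the base-labile aryl silyl ether, so that one operation and acidification give the hydroxy acid, the moderate temperature guarding the Z alkene against isomerisation.

Compound list
1 | (R)-(−)-linalool | CC(C)=CCC[C@](O)(C)C=C | starting material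
2 | trichloroethylene | ClC=C(Cl)Cl | starting material
3 | potassium (R)-linaloolate | CC(C)=CCC[C@]([O-])(C)C=C.[K+] | intermediate
4 | dichloroacetylene | ClC#CCl | intermediate
5 | (R)-3-[(E)-1,2-dichloroethenyloxy]-3,7-dimethylocta-1,6-diene | CC(C)=CCC[C@](O/C(Cl)=C\Cl)(C)C=C | intermediate
6 | 9-{3-[(E)-1,2-dichloroethenyloxy]-3,7-dimethyloct-6-en-1-yl}-9-borabicyclo[3.3.1]nonane (same spatial arrangement as 5; formally S because the boron-bearing branch ranks lower) | CC(C)=CCC[C@](O/C(Cl)=C\Cl)(C)CCB1C2CCCC1CCC2 | intermediate
7 | (R)-3-[(E)-1,2-dichloroethenyloxy]-3,7-dimethyloct-6-en-1-ol | CC(C)=CCC[C@](O/C(Cl)=C\Cl)(C)CCO | intermediate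
8 | (R)-6-[(E)-1,2-dichloroethenyloxy]-8-iodo-2,6-dimethyloct-2-ene | CC(C)=CCC[C@](O/C(Cl)=C\Cl)(C)CCI | intermediate
9 | propyne | CC#C | starting material
10 | 1-propynyllithium | [Li]C#CC | intermediate
11 | (R)-6-[(E)-1,2-dichloroethenyloxy]-2,6-dimethylundec-2-en-9-yne | CC(C)=CCC[C@](O/C(Cl)=C\Cl)(C)CCC#CC | intermediate
12 | (R)-6-(chloroethynyloxy)-2,6-dimethylundec-2-en-9-yne | CC(C)=CCC[C@](OC#CCl)(C)CCC#CC | intermediate
13 | lithium acetylide of 14 | CC(C)=CCC[C@](OC#C[Li])(C)CCC#CC | intermediate
14 | (R)-6-(ethynyloxy)-2,6-dimethylundec-2-en-9-yne | CC(C)=CCC[C@](OC#C)(C)CCC#CC | intermediate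
15 | 2-ethynyl-4,4,5,5-tetramethyl-1,3,2-dioxaborolane | C#CB1OC(C)(C)C(C)(C)O1 | starting material
16 | 2-[(2R)-2,5-dimethyl-2-(4-methylpent-3-en-1-yl)chroman-7-yl]-4,4,5,5-tetramethyl-1,3,2-dioxaborolane | CC(C)=CCC[C@]1(C)CCc2c(C)cc(B3OC(C)(C)C(C)(C)O3)cc2O1 | intermediate
17 | (2R)-2,5-dimethyl-2-(4-methylpent-3-en-1-yl)chroman-7-ol | CC(C)=CCC[C@]1(C)CCc2c(C)cc(O)cc2O1 | intermediate
18 | TBS ether of 17 | CC(C)=CCC[C@]1(C)CCc2c(C)cc(O[Si](C)(C)C(C)(C)C)cc2O1 | intermediate
19 | (E)-5-[(2R)-7-(tert-butyldimethylsilyloxy)-2,5-dimethylchroman-2-yl]-2-methylpent-2-enal | O=C/C(C)=C/CC[C@]1(C)CCc2c(C)cc(O[Si](C)(C)C(C)(C)C)cc2O1 | intermediate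
20 | (E)-5-[(2R)-7-(tert-butyldimethylsilyloxy)-2,5-dimethylchroman-2-yl]-2-methylpent-2-en-1-ol | OC/C(C)=C/CC[C@]1(C)CCc2c(C)cc(O[Si](C)(C)C(C)(C)C)cc2O1 | intermediate
21 | (2R)-2-[(E)-5-bromo-4-methylpent-3-en-1-yl]-7-(tert-butyldimethylsilyloxy)-2,5-dimethylchroman | BrC/C(C)=C/CC[C@]1(C)CCc2c(C)cc(O[Si](C)(C)C(C)(C)C)cc2O1 | intermediate
22 | acetaldehyde | CC=O | starting material
23 | tert-butylamine | CC(C)(C)N | starting material
24 | (E)-N-tert-butylethanimine | C/C=N/C(C)(C)C | intermediate
25 | N-lithio-N-tert-butylethenamine (lithiated 24) | [Li]N(C=C)C(C)(C)C | intermediate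
26 | N-tert-butyl imine of 27 (E at C=N, E at C3'=C4', 2R) | CC(C)(C)/N=C/CC/C(C)=C/CC[C@]1(C)CCc2c(C)cc(O[Si](C)(C)C(C)(C)C)cc2O1 | intermediate
27 | (E)-7-[(2R)-7-(tert-butyldimethylsilyloxy)-2,5-dimethylchroman-2-yl]-4-methylhept-4-enal | O=CCC/C(C)=C/CC[C@]1(C)CCc2c(C)cc(O[Si](C)(C)C(C)(C)C)cc2O1 | intermediate
28 | ethyl 2-[bis(2,2,2-trifluoroethoxy)phosphoryl]propanoate (racemic) | CCOC(=O)C(C)P(=O)(OCC(F)(F)F)OCC(F)(F)F | starting material
29 | potassium salt of 28 | CCOC(=O)[C-](C)P(=O)(OCC(F)(F)F)OCC(F)(F)F.[K+] | intermediate
30 | ethyl (2Z,6E)-9-[(2R)-7-(tert-butyldimethylsilyloxy)-2,5-dimethylchroman-2-yl]-2,6-dimethylnona-2,6-dienoate | C/C(=C/CC/C(C)=C/CC[C@]1(C)CCc2c(C)cc(O[Si](C)(C)C(C)(C)C)cc2O1)C(=O)OCC | intermediate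
31 | (2Z,6E)-9-[(2R)-7-hydroxy-2,5-dimethylchroman-2-yl]-2,6-dimethylnona-2,6-dienoic acid | C/C(=C/CC/C(C)=C/CC[C@]1(C)CCc2c(C)cc(O)cc2O1)C(=O)O | target

Total step count: 14. Longest linear sequence: 13 steps (steps 1–10 and 12–14; step 11 is a side branch).

Steps most likely to fail

1. Step 6.
- **What may go wrong:** The ynol ether may fragment by the retro-ene path before the metal engages it. The diyne or the boronate may couple with itself. Regiocontrol may erode, because the polarisation of the alkoxyalkyne and of the borylalkyne pulls against the steric preference.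
- **Fallback:** This uses known chemistry only, with the pyran ring closed on a preformed arene. It sets out from 1 and comes back at 18. Commercial 3-bromo-5-methylphenol (Cc1cc(O)cc(Br)c1) is iodinated para to the hydroxyl (N-iodosuccinimide, cat. TsOH, MeCN) to 3-bromo-4-iodo-5-methylphenol F1. F1 is silylated (TBSCl, imidazole) to its TBS ether F2. Compound 1 is hydroborated with 9-BBN (2.2 equiv) to the O,C-bis(boryl) adduct F3. F3 enters a B-alkyl Suzuki–Miyaura coupling at the more reactive C–I bond of F2 (PdCl2(dppf), K3PO4, THF/DMF/H2O) and gives the bromoaryl tertiary alcohol F4. An intramolecular Buchwald–Hartwig etherification (Pd(OAc)2, 2-(di-tert-butylphosphino)-1,1'-binaphthyl, Cs2CO3, toluene, 80 °C) then forms O1–C8a and gives 18. The carbinol C–O bond, and so the configuration, is untouched.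

2. Step 5.
- **What may go wrong:** The terminal ynol ether may decay thermally or under acid during work-up and handling. Excess n-BuLi may lithiate the propargylic position.
- **Fallback:** It sets out from 11 and comes back at 14. The lithium acetylide 13 is not protonated but trapped with Me3SiCl at −78 °C to give the C-silylated ynol ether F5. F5 has no acidic alkyne hydrogen, tolerates chromatography on deactivated silica and can be stored cold. K2CO3 in MeOH at 0 °C releases 14 directly before step 6.

3. Step 9.
- **What may go wrong:** Conversion may stay incomplete, the allylic position may be over-oxidised, and the oxidant may attack the electron-rich ring or its benzylic positions.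
- **Fallback:** It sets out from 18 and comes back at 27, so it also replaces steps 10 and 12. Epoxidation (mCPBA, NaHCO3, CH2Cl2, 0 °C) gives the trisubstituted epoxide F6. Isomerisation with Al(Oi-Pr)3 in hot toluene gives the isopropenyl carbinol F7. A Johnson–Claisen rearrangement (triethyl orthoacetate, cat. propionic acid, 140 °C) builds C5'–C6' and the E alkene through a chair transition state and gives the ethyl heptenoate F8. Reduction with i-Bu2AlH (toluene, −78 °C) gives 27.

Further compounds
F1 | step 6 | 3-bromo-4-iodo-5-methylphenol | Cc1cc(O)cc(Br)c1I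
F2 | step 6 | (3-bromo-4-iodo-5-methylphenoxy)(tert-butyl)dimethylsilane | Cc1cc(O[Si](C)(C)C(C)(C)C)cc(Br)c1I
F3 | step 6 | O,C-bis(9-borabicyclo[3.3.1]nonan-9-yl) adduct of (R)-linalool (spatial arrangement of 1 kept) | CC(C)=CCC[C@](OB1C2CCCC1CCC2)(C)CCB1C2CCCC1CCC2
F4 | step 6 | (R)-1-[2-bromo-4-(tert-butyldimethylsilyloxy)-6-methylphenyl]-3,7-dimethyloct-6-en-3-ol | CC(C)=CCC[C@](O)(C)CCc1c(C)cc(O[Si](C)(C)C(C)(C)C)cc1Br
F5 | step 5 | (R)-{[(2,6-dimethylundec-2-en-9-yn-6-yl)oxy]ethynyl}trimethylsilane | CC(C)=CCC[C@](OC#C[Si](C)(C)C)(C)CCC#CC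
F6 | step 9 | C3'–C4' epoxide of 18 (both oxirane epimers, C2 spatially unchanged) | CC1(C)OC1CC[C@]1(C)CCc2c(C)cc(O[Si](C)(C)C(C)(C)C)cc2O1
F7 | step 9 | 5-[7-(tert-butyldimethylsilyloxy)-2,5-dimethylchroman-2-yl]-2-methylpent-1-en-3-ol (both carbinol epimers, C2 spatially unchanged) | C=C(C)C(O)CC[C@]1(C)CCc2c(C)cc(O[Si](C)(C)C(C)(C)C)cc2O1
F8 | step 9 | ethyl (E)-7-[(2R)-7-(tert-butyldimethylsilyloxy)-2,5-dimethylchroman-2-yl]-4-methylhept-4-enoate | CCOC(=O)CC/C(C)=C/CC[C@]1(C)CCc2c(C)cc(O[Si](C)(C)C(C)(C)C)cc2O1
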